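**Retrosynthetic overview**
1. Target 10 ← 9 by O-methylation of the C2 hydroxyl of ring A (last step).
2. 9 ← 7 + 8: the bond from the ring B oxygen to C1 of ring A is made by rhodium-carbene insertion into the O–H bond of 2,4-dibromophenol 8. The strategy rests on the two adjacent oxygen-bearing carbons of ring A, C1 (O-aryl) and C2 (OMe): this catechol pattern maps onto an ortho-quinone diazide with the diazo group on C1 and the carbonyl on C2.
3. 7 ← 5 ← 4 ← 3: diazotisation of the ortho-aminophenol, which comes from ortho-nitration of the symmetric 3,4,5-tribromophenol followed by reduction.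
4. 3 ← 1: one-pot iridium C–H borylation and oxidation at the only unhindered C–H of 1,2,3-tribromobenzene.
5. No ring is built: rings A and B are bought as benzenes; ring A is functionalised first and then joined to ring B.

Key step: step 5

Remark: ring A is numbered as in the target throughout (C1 aryloxy carbon, C2 methoxy carbon, C3 H, C4 to C6 Br). The quinone diazide 7 is assumed to be handled in solution, cold and in the dark, and never dried in bulk.

Step 1
Reactants: 1 1,2,3-tribromobenzene
Product: 3 3,4,5-tribromophenol, via 3,4,5-tribromophenylboronic acid pinacol ester 2 (not isolated)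
Conditions: [Ir(OMe)(cod)]2 (1.5 mol%), 4,4'-di-tert-butyl-2,2'-bipyridine (3 mol%), B2pin2 (1.0 equiv), THF, 80 °C; evaporate volatiles; then Oxone (KHSO5, 1.1 equiv), acetone/H2O, rt
Reagents that add atoms: Oxone (potassium peroxymonosulfate), [K+].[O-]S(=O)(=O)OO
Why: Iridium-catalysed C–H borylation is sterically governed and should touch only the one C–H of 1 that has no ortho bromine, and Oxone oxidation of the C–B bond (aryl shift from boron to oxygen, then hydrolysis) should give the phenol with the three C–Br bonds intact.

Step 2
Reactants: 3 3,4,5-tribromophenol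
Product: 4 3,4,5-tribromo-2-nitrophenol
Conditions: HNO3 (65%, 1.05 equiv), AcOH, 10–15 °C
Reagents that add atoms: nitric acid, O[N+](=O)[O-]
Why: Electrophilic aromatic nitration directed by the hydroxyl group to its two free ortho carbons, which are equivalent by symmetry, should give a single mononitro isomer, while the para carbon is blocked by bromine and one equivalent of acid at low temperature limits dinitration.

Step 3
Reactants: 4 3,4,5-tribromo-2-nitrophenol
Product: 5 2-amino-3,4,5-tribromophenol
Conditions: Fe powder, AcOH, EtOH/H2O, 60 °C; used promptly under N2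
Reagents that add atoms: none
Why: Dissolving-metal (Béchamp-type) reduction with iron in acetic acid should take the nitro group to the amine without touching the aryl bromides, which hydrogenation over palladium would endanger.

Step 4
Reactants: 5 2-amino-3,4,5-tribromophenol
Product: 7 3,4,5-tribromo-6-diazocyclohexa-2,4-dien-1-one, via 2,3,4-tribromo-6-hydroxybenzenediazonium hydrogensulfate 6 (not isolated)
Conditions: NaNO2, H2SO4, AcOH/H2O, 0–5 °C; then NaOAc to pH 5, extraction into CH2Cl2, dark
Reagents that add atoms: sodium nitrite, [Na+].[O-]N=O
Why: Diazotisation of an ortho-aminophenol gives the hydroxydiazonium ion 6, which the three bromines make strongly acidic, so acetate buffering should remove the phenolic proton to give the neutral ortho-quinone diazide 7, and the non-nucleophilic hydrogensulfate medium avoids halide exchange at the bromines ortho and para to the diazonium group.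

Step 5
Reactants: 7 3,4,5-tribromo-6-diazocyclohexa-2,4-dien-1-one; 8 2,4-dibromophenol (3 equiv)
Product: 9 3,4,5-tribromo-2-(2,4-dibromophenoxy)phenol
Conditions: Rh2(OAc)4 (2 mol%), 1,2-dichloroethane, 60 °C, slow addition of 7 to 8 and catalyst, dark, N2
Reagents that add atoms: none
Why: Rh2(OAc)4 adds to the diazo carbon C1 of 7 and expels N2 to give an electrophilic rhodium carbene that behaves as a 2-oxidophenyl cation; the hydroxyl oxygen of 8 attacks C1 to form an oxonium ylide, and proton transfer to the former carbonyl oxygen restores aromatic ring A as the 2-aryloxyphenol 9. The closest known reaction type is the rhodium-carbene O–H insertion of quinone diazides and diazonaphthoquinones into alcohols and phenols, which gives hydroxyaryl ethers. No ring is closed and no stereocenter is formed. The step needs site selectivity, which the position of the diazo group secures (the ether oxygen ends on C1 next to C6–Br and the free hydroxyl on C2), and chemoselectivity for O–H insertion over Wolff ring contraction, C-arylation of 8 and carbene dimerisation. Metal catalysis in the dark at moderate temperature instead of photolysis disfavours the Wolff path, the para carbon and one ortho carbon of 8 carry bromine and its ring is electron-poor, and slow addition of 7 to an excess of 8 keeps the carbene away from unreacted diazide and from the hydroxyl of 9.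

Step 6
Reactants: 9 3,4,5-tribromo-2-(2,4-dibromophenoxy)phenol
Product: 10 1,2,3-tribromo-4-(2,4-dibromophenoxy)-5-methoxybenzene
Conditions: MeI, K2CO3, acetone, 40 °C
Reagents that add atoms: iodomethane, CI
Why: Williamson ether synthesis, in which the phenoxide of 9 formed by K2CO3 is methylated by SN2 attack on iodomethane, should proceed cleanly because the diaryl ether and the five aryl bromides are inert to these conditions.

**Compound list**
1 | 1,2,3-tribromobenzene | Brc1cccc(Br)c1Br | starting material
2 | 2-(3,4,5-tribromophenyl)-4,4,5,5-tetramethyl-1,3,2-dioxaborolane (3,4,5-tribromophenylboronic acid pinacol ester) | CC1(C)OB(OC1(C)C)c1cc(Br)c(Br)c(Br)c1 | intermediate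
3 | 3,4,5-tribromophenol | Oc1cc(Br)c(Br)c(Br)c1 | intermediate
4 | 3,4,5-tribromo-2-nitrophenol | Oc1cc(Br)c(Br)c(Br)c1[N+](=O)[O-] | intermediate
5 | 2-amino-3,4,5-tribromophenol | Nc1c(O)cc(Br)c(Br)c1Br | intermediate
6 | 2,3,4-tribromo-6-hydroxybenzenediazonium hydrogensulfate | Oc1cc(Br)c(Br)c(Br)c1[N+]#N.OS(=O)(=O)[O-] | intermediate
7 | 3,4,5-tribromo-6-diazocyclohexa-2,4-dien-1-one | O=C1C=C(Br)C(Br)=C(Br)C1=[N+]=[N-] | intermediate
8 | 2,4-dibromophenol | Oc1ccc(Br)cc1Br | starting material
9 | 3,4,5-tribromo-2-(2,4-dibromophenoxy)phenol | Oc1cc(Br)c(Br)c(Br)c1Oc1ccc(Br)cc1Br | intermediate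
10 | 1,2,3-tribromo-4-(2,4-dibromophenoxy)-5-methoxybenzene | COc1cc(Br)c(Br)c(Br)c1Oc1ccc(Br)cc1Br | target

Total step count: 6. Longest linear sequence: 6 steps (1 to 10).

**Steps most likely to fail**

Step 5 (key step). The rhodium carbene may be diverted: attack on the free ortho C–H of 8, coupling with unreacted diazide, or a second insertion into the hydroxyl of 9. Insertion may also be slow, because 8 is a weak oxygen nucleophile and the carbene carbon sits next to a bromine. The fallback reverses the roles of the two rings and uses a metal-free iodonium arylation; it sets out from nitrophenol 4 and comes back at target 10. Methylation of 4 (MeI, K2CO3, acetone) would give 1,2,3-tribromo-5-methoxy-4-nitrobenzene F1. Reduction with Fe in AcOH would give 2,3,4-tribromo-6-methoxyaniline F2. Diazotisation (NaNO2, H2SO4, AcOH/H2O, 0 °C) would give 2,3,4-tribromo-6-methoxybenzenediazonium hydrogensulfate F3, which is hydrolysed with Cu2O and Cu(NO3)2 in water at room temperature to 2,3,4-tribromo-6-methoxyphenol F4. In parallel, commercial 2,4-dibromo-1-iodobenzene is oxidised with mCPBA and TsOH·H2O in MeCN and trapped with 1,3,5-trimethoxybenzene to give (2,4-dibromophenyl)(2,4,6-trimethoxyphenyl)iodonium tosylate F5. O-Arylation of F4 with F5 (K2CO3, MeCN, 50 °C) should transfer only the dibromophenyl group, the electron-rich trimethoxyphenyl group staying on iodine, and give 10 directly.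

Step 2. The nitronium ion may attack ipso at the para C–Br carbon with loss of bromine, nitrate the second ortho carbon as well, or oxidise the phenol. The fallback brings in the nitrogen by azo coupling instead of nitration; it sets out from phenol 3 and comes back at aminophenol 5. Coupling of the phenoxide of 3 with commercial 4-nitrobenzenediazonium tetrafluoroborate (aq. NaOH/THF, 0 °C) would occur at the free ortho carbon and give 3,4,5-tribromo-2-[(E)-(4-nitrophenyl)diazenyl]phenol F6. Reductive cleavage of the N=N bond with Na2S2O4 (aq. EtOH, 70 °C) would then give 5, with the water-soluble diamine removed by an acid wash.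

Step 4. Nitrogen may be lost from the diazide under light or on concentration, and the diazonium ion may azo-couple with aminophenol that is not yet diazotised. The fallback stores the nitrogen as a salt and never isolates the neutral diazide; it sets out from 5 and comes back at 9. Non-aqueous diazotisation (tBuONO, HBF4·OEt2, THF, −10 °C, then Et2O) would precipitate 2,3,4-tribromo-6-hydroxybenzenediazonium tetrafluoroborate F7, which can be kept cold. It is stirred with NaOAc in 1,2-dichloroethane/MeCN at 0 °C, and the cold filtrate, which holds 7, is added without concentration to Rh2(OAc)4 and 8 under the conditions of step 5.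

**Further compounds**
F1 | step 5 | 1,2,3-tribromo-5-methoxy-4-nitrobenzene | COc1cc(Br)c(Br)c(Br)c1[N+](=O)[O-]
F2 | step 5 | 2,3,4-tribromo-6-methoxyaniline | COc1cc(Br)c(Br)c(Br)c1N
F3 | step 5 | 2,3,4-tribromo-6-methoxybenzenediazonium hydrogensulfate | COc1cc(Br)c(Br)c(Br)c1[N+]#N.OS(=O)(=O)[O-]
F4 | step 5 | 2,3,4-tribromo-6-methoxyphenol | COc1cc(Br)c(Br)c(Br)c1O
F5 | step 5 | (2,4-dibromophenyl)(2,4,6-trimethoxyphenyl)iodonium 4-methylbenzenesulfonate | COc1cc(OC)c([I+]c2ccc(Br)cc2Br)c(OC)c1.Cc1ccc(cc1)S(=O)(=O)[O-]
F6 | step 2 | 3,4,5-tribromo-2-[(E)-(4-nitrophenyl)diazenyl]phenol | Oc1cc(Br)c(Br)c(Br)c1/N=N/c1ccc(cc1)[N+](=O)[O-]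
F7 | step 4 | 2,3,4-tribromo-6-hydroxybenzenediazonium tetrafluoroborate | Oc1cc(Br)c(Br)c(Br)c1[N+]#N.F[B-](F)(F)F
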